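**Retrosynthetic overview**
- The strategy rests on the cyclohexane substitution pattern: quaternary C1 (CH3, vinyl) next to C2 (isopropenyl), with the side chain on C4. This is a 4-vinylverbanone whose CMe2 bridge has been peeled off the bridgehead beside the ketone (pinane C4 = ring C1, pinane C5 = ring C2, pinane C1 = ring C4, pinane C6 with its two methyls = the isopropenyl group).
- Disconnections: the two acetates; then the ring C4–C(sp2) bond, made by palladium-catalysed α-alkenylation of a regiodefined enolate (from an enol acetate) with an (E)-alkenyl iodide, the neighbouring ring oxygen being excised afterwards.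
- The enol acetate comes from Lewis-acid heterolysis of the C1–C6 cyclobutane bond of 4-vinyl-cis-verbanone, itself from (1S,5S)-verbenone and a vinyl cuprate.
- The iodide comes from 2,3-O-isopropylidene-D-erythronolactone: C2/C3 become the acetoxy carbons, C1 is homologated to the methyl alkyne (alkene side), C4 becomes the CMe2OH carbon.
- Ring order: the only carbocycle, the six-membered ring, is present in verbenone from the start; no ring is formed, the four-membered ring is opened in step 2, and the dioxolane is only a protecting group.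

Key step: step 2

Remark on the chemistry: lactol 7 is used as an anomeric mixture, and alcohol 19 and thionocarbonate 20 as mixtures of carbinol epimers, since that centre is removed in step 14.

Step 1
Reactants: 1 (1S,5S)-(−)-verbenone; 2 vinylmagnesium bromide
Product: 4 (1S,4R,5R)-4,6,6-trimethyl-4-vinylbicyclo[3.1.1]heptan-2-one (vinyl anti to the CMe2 bridge), via silyl enol ether 3 (not isolated)
Conditions: CuBr·SMe2 (10 mol %), TMSCl, THF, −40 °C; then 1 M HCl aq.
Reagents that add atoms: none
Why: Copper-catalysed, TMSCl-accelerated conjugate addition of the vinyl Grignard reagent to the β,β-disubstituted enone should deliver vinyl to C4 from the face of the CH2 bridge, away from the gem-dimethyl bridge, which fixes the quaternary centre with vinyl anti to CMe2.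

Step 2
Reactants: 4 (1S,4R,5R)-4,6,6-trimethyl-4-vinylbicyclo[3.1.1]heptan-2-one
Product: 5 (4R,5R)-4-isopropenyl-5-methyl-5-vinylcyclohex-1-en-1-yl acetate
Conditions: Zn(OAc)2, BF3·OEt2, Ac2O, 0 °C to rt
Reagents that add atoms: acetic anhydride, CC(=O)OC(C)=O
Why: Coordination of BF3 (with Zn(OAc)2 as acetate buffer) to the C2 carbonyl lets the strained C1–C6 cyclobutane bond, which lies nearly parallel to the carbonyl π* orbital, ionise into a metal enolate and a tertiary 2-propyl cation on C5; Ac2O acylates the enolate oxygen and acetate removes a methyl proton, giving the C1=C2 enol acetate and the isopropenyl group. The closest known reaction is the Lewis-acid/acetic anhydride opening of nopinone and cis-verbanone to 4-isopropenylcyclohex-1-enyl acetates, applied here to a ketone with a methyl/vinyl quaternary carbon next to the cation-bearing carbon. No ring is closed: the bicyclo[3.1.1]heptane loses its four-membered ring and leaves the six-membered carbocycle C1–C2–C3–C4–C5–C7. No stereocentre is created; C4 and C5 take no part in the bond breaking and keep the configurations set by step 1 and by verbenone, while C1 becomes sp2. The step needs heterolysis of C1–C6 only (C5–C6 cleavage would give no enolate, C1–C7 cleavage a primary cation) and proton loss from CH3 instead of from C5–H, which the buffered acetate medium, low temperature and the more accessible methyl hydrogens should secure. Because the enol double bond can only form toward the former bridgehead, the position of the later side-chain attachment is fixed in the same operation.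

Step 3
Reactants: 6 2,3-O-isopropylidene-D-erythronolactone
Product: 7 2,3-O-isopropylidene-D-erythrofuranose (lactol)
Conditions: DIBAL-H, CH2Cl2, −78 °C; Rochelle salt work-up
Reagents that add atoms: none
Why: Partial hydride reduction of a γ-lactone with DIBAL-H at low temperature should stop at the stable tetrahedral aluminate and give the lactol without touching the two dioxolane stereocentres.

Step 4
Reactants: 7 2,3-O-isopropylidene-D-erythrofuranose
Product: 8 [(4R,5S)-5-ethynyl-2,2-dimethyl-1,3-dioxolan-4-yl]methanol (cis-dioxolane)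
Conditions: dimethyl (1-diazo-2-oxopropyl)phosphonate, K2CO3, MeOH, 0 °C to rt
Reagents that add atoms: dimethyl (1-diazo-2-oxopropyl)phosphonate, COP(=O)(OC)C(=[N+]=[N-])C(C)=O
Why: Ohira–Bestmann (Seyferth–Gilbert) homologation of the open-chain aldehyde tautomer of the lactol should turn lactone C1 into a terminal alkyne and release the C4 hydroxyl, the mild carbonate base leaving the cis-dioxolane centres in place.

Step 5
Reactants: 8 [(4R,5S)-5-ethynyl-2,2-dimethyl-1,3-dioxolan-4-yl]methanol
Product: 9 (4S,5S)-5-ethynyl-2,2-dimethyl-1,3-dioxolane-4-carboxylic acid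
Conditions: TEMPO (cat.), PhI(OAc)2, MeCN/H2O (pH 7 buffer), rt
Reagents that add atoms: water, O
Why: Oxoammonium (TEMPO/PhI(OAc)2) oxidation in aqueous acetonitrile should take the primary alcohol through the aldehyde hydrate to the acid under near-neutral conditions, so the α-alkoxy centre is not epimerised and the alkyne is untouched.

Step 6
Reactants: 9 (4S,5S)-5-ethynyl-2,2-dimethyl-1,3-dioxolane-4-carboxylic acid
Product: 10 methyl (4S,5S)-5-ethynyl-2,2-dimethyl-1,3-dioxolane-4-carboxylate
Conditions: TMSCHN2, MeOH/PhMe, 0 °C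
Reagents that add atoms: trimethylsilyldiazomethane, C[Si](C)(C)C=[N+]=[N-]
Why: Esterification of the acid with trimethylsilyldiazomethane in methanol is a base-free methylation that should preserve the epimerisable α-centre and the acetonide.

Step 7
Reactants: 10 methyl (4S,5S)-5-ethynyl-2,2-dimethyl-1,3-dioxolane-4-carboxylate
Product: 11 2-[(4S,5S)-5-ethynyl-2,2-dimethyl-1,3-dioxolan-4-yl]propan-2-ol
Conditions: MeMgBr (4 equiv), THF, 0 °C to rt; NH4Cl aq.
Reagents that add atoms: methylmagnesium bromide, C[Mg]Br
Why: Double Grignard addition to the ester should give the tertiary carbinol, one further equivalent being consumed in reversible deprotonation of the alkyne C–H, which returns on work-up.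

Step 8
Reactants: 11 2-[(4S,5S)-5-ethynyl-2,2-dimethyl-1,3-dioxolan-4-yl]propan-2-ol
Product: 12 (4S,5S)-4-ethynyl-2,2-dimethyl-5-[2-(triethylsilyloxy)propan-2-yl]-1,3-dioxolane
Conditions: TESOTf, 2,6-lutidine, CH2Cl2, 0 °C
Reagents that add atoms: triethylsilyl trifluoromethanesulfonate, CC[Si](CC)(CC)OS(=O)(=O)C(F)(F)F
Why: Silylation with the silyl triflate and a hindered pyridine base is the standard way to protect a tertiary alcohol and does not affect the alkyne or the acetonide.

Step 9
Reactants: 12 (4S,5S)-4-ethynyl-2,2-dimethyl-5-[2-(triethylsilyloxy)propan-2-yl]-1,3-dioxolane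
Product: 14 (4S,5S)-2,2-dimethyl-4-(prop-1-yn-1-yl)-5-[2-(triethylsilyloxy)propan-2-yl]-1,3-dioxolane, via lithium acetylide 13 (not isolated)
Conditions: n-BuLi, THF, −78 °C; then MeI, DMPU, −78 °C to rt
Reagents that add atoms: iodomethane, CI
Why: Deprotonation of the terminal alkyne and alkylation of the acetylide with iodomethane is a routine acetylide C-methylation that leaves the silyl ether, acetonide and stereocentres alone.

Step 10
Reactants: 14 (4S,5S)-2,2-dimethyl-4-(prop-1-yn-1-yl)-5-[2-(triethylsilyloxy)propan-2-yl]-1,3-dioxolane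
Product: 16 (4S,5S)-4-[(E)-2-iodoprop-1-en-1-yl]-2,2-dimethyl-5-[2-(triethylsilyloxy)propan-2-yl]-1,3-dioxolane, via alkenylzirconocene chloride 15 (not isolated)
Conditions: Cp2Zr(H)Cl (2.5 equiv), THF, 50 °C; then I2, THF, 0 °C
Reagents that add atoms: iodine, II
Why: Syn hydrozirconation with excess Schwartz reagent under warming should equilibrate zirconium onto the less hindered methyl-bearing alkyne carbon, and iodinolysis with retention then gives the (E)-alkenyl iodide with iodine trans to the dioxolane carbon.

Step 11
Reactants: 5 (4R,5R)-4-isopropenyl-5-methyl-5-vinylcyclohex-1-en-1-yl acetate; 16 (E)-alkenyl iodide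
Product: 18 (2S,4R,5R)-4-isopropenyl-5-methyl-5-vinyl-2-[(E)-1-{(4S,5S)-2,2-dimethyl-5-[2-(triethylsilyloxy)propan-2-yl]-1,3-dioxolan-4-yl}prop-1-en-2-yl]cyclohexan-1-one, via tributyltin enolate 17 (not isolated)
Conditions: Bu3SnOMe, PhMe, 80 °C; then 16, PdCl2[P(o-tol)3]2 (5 mol %), PhMe, 100 °C; then Et3N (cat.), CH2Cl2, rt
Reagents that add atoms: none
Why: Migita–Kosugi-type α-alkenylation, in which Bu3SnOMe turns the enol acetate into the regiodefined tin enolate that transmetalates to the alkenylpalladium species formed by oxidative addition of the iodide to zerovalent palladium and reductively eliminates with retention of the E geometry; the new α-stereocentre is doubly activated and should equilibrate to the chair with the side chain equatorial and cis to the isopropenyl group.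

Step 12
Reactants: 18 α-alkenyl ketone
Product: 19 the corresponding cyclohexanol (ring C=O reduced to CHOH, carbinol epimers)
Conditions: NaBH4, CeCl3·7H2O, MeOH, −20 °C
Reagents that add atoms: none
Why: Luche-type borohydride reduction should reduce the ketone quickly under weakly basic conditions, limiting enolisation of the β,γ-unsaturated ketone, and the configuration of the new carbinol is irrelevant because it is removed later.

Step 13
Reactants: 19 cyclohexanol
Product: 20 the O-phenyl thionocarbonate of 19
Conditions: PhOC(S)Cl, pyridine, DMAP (cat.), CH2Cl2, rt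
Reagents that add atoms: O-phenyl chlorothionoformate, S=C(Cl)Oc1ccccc1
Why: DMAP-catalysed acylation of the secondary alcohol with phenyl chlorothionoformate gives the radical-labile thiocarbonyl derivative without strong base, so the allylic dioxolane, silyl ether and alkenes are not endangered.

Step 14
Reactants: 20 O-phenyl thionocarbonate
Product: 21 (4S,5S)-2,2-dimethyl-4-{(E)-2-[(1S,3R,4R)-3-isopropenyl-4-methyl-4-vinylcyclohexyl]prop-1-en-1-yl}-5-[2-(triethylsilyloxy)propan-2-yl]-1,3-dioxolane
Conditions: Bu3SnH (high concentration), AIBN (cat.), PhMe, 90 °C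
Reagents that add atoms: none
Why: Barton–McCombie deoxygenation, in which the stannyl radical adds to the thiocarbonyl, the secondary ring radical is released and is trapped by the tin hydride faster than it can cyclise onto the neighbouring alkenes; the adjacent C–H stereocentre is not involved.

Step 15
Reactants: 21 protected lobane
Product: 22 (3S,4S,5E)-2-methyl-6-[(1S,3R,4R)-3-isopropenyl-4-methyl-4-vinylcyclohexyl]hept-5-ene-2,3,4-triol
Conditions: AcOH/H2O/THF (4:1:1), 45 °C
Reagents that add atoms: none
Why: Mild aqueous acid hydrolysis should cleave both the isopropylidene acetal and the triethylsilyl ether while being too weak to hydrate the 1,1-disubstituted alkenes or ionise the allylic C–O bond, so the diol configuration is retained.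

Step 16
Reactants: 22 lobane triol
Product: 23 (3S,4S,5E)-2-hydroxy-2-methyl-6-[(1S,3R,4R)-3-isopropenyl-4-methyl-4-vinylcyclohexyl]hept-5-ene-3,4-diyl diacetate (target)
Conditions: Ac2O, pyridine, DMAP (0.1 equiv), CH2Cl2, 0 °C to rt
Reagents that add atoms: acetic anhydride, CC(=O)OC(C)=O
Why: DMAP-catalysed acetylation esterifies the two secondary hydroxyls far faster than the hindered tertiary one, so with limited time and catalyst the tertiary alcohol should stay free.

**Compound list**
1 | (1S,5S)-(−)-verbenone | CC1=CC(=O)[C@H]2C[C@@H]1C2(C)C | starting material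
2 | vinylmagnesium bromide | C=C[Mg]Br | starting material
3 | trimethylsilyl enol ether of 4 (C2=C3 enol) | C=C[C@@]1(C)C=C(O[Si](C)(C)C)[C@H]2C[C@@H]1C2(C)C | intermediate
4 | (1S,4R,5R)-4,6,6-trimethyl-4-vinylbicyclo[3.1.1]heptan-2-one | C=C[C@@]1(C)CC(=O)[C@H]2C[C@@H]1C2(C)C | intermediate
5 | (4R,5R)-4-isopropenyl-5-methyl-5-vinylcyclohex-1-en-1-yl acetate | C=C[C@@]1(C)CC(OC(C)=O)=CC[C@@H]1C(=C)C | intermediate
6 | 2,3-O-isopropylidene-D-erythronolactone | O=C1[C@@H]2OC(C)(C)O[C@@H]2CO1 | starting material
7 | 2,3-O-isopropylidene-D-erythrofuranose (anomeric mixture) | OC1[C@@H]2OC(C)(C)O[C@@H]2CO1 | intermediate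
8 | [(4R,5S)-5-ethynyl-2,2-dimethyl-1,3-dioxolan-4-yl]methanol | C#C[C@@H]1OC(C)(C)O[C@@H]1CO | intermediate
9 | (4S,5S)-5-ethynyl-2,2-dimethyl-1,3-dioxolane-4-carboxylic acid | C#C[C@@H]1OC(C)(C)O[C@@H]1C(=O)O | intermediate
10 | methyl (4S,5S)-5-ethynyl-2,2-dimethyl-1,3-dioxolane-4-carboxylate | C#C[C@@H]1OC(C)(C)O[C@@H]1C(=O)OC | intermediate
11 | 2-[(4S,5S)-5-ethynyl-2,2-dimethyl-1,3-dioxolan-4-yl]propan-2-ol | C#C[C@@H]1OC(C)(C)O[C@@H]1C(C)(C)O | intermediate
12 | triethylsilyl ether of 11 | C#C[C@@H]1OC(C)(C)O[C@@H]1C(C)(C)O[Si](CC)(CC)CC | intermediate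
13 | lithium acetylide of 12 | [Li]C#C[C@@H]1OC(C)(C)O[C@@H]1C(C)(C)O[Si](CC)(CC)CC | intermediate
14 | (4S,5S)-2,2-dimethyl-4-(prop-1-yn-1-yl)-5-[2-(triethylsilyloxy)propan-2-yl]-1,3-dioxolane | CC#C[C@@H]1OC(C)(C)O[C@@H]1C(C)(C)O[Si](CC)(CC)CC | intermediate
15 | (E)-alkenylzirconocene chloride (Zr on the methyl-bearing carbon) | C/C(=C\[C@@H]1OC(C)(C)O[C@@H]1C(C)(C)O[Si](CC)(CC)CC)[Zr](Cl)(C1C=CC=C1)C1C=CC=C1 | intermediate
16 | (4S,5S)-4-[(E)-2-iodoprop-1-en-1-yl]-2,2-dimethyl-5-[2-(triethylsilyloxy)propan-2-yl]-1,3-dioxolane | I/C(C)=C/[C@@H]1OC(C)(C)O[C@@H]1C(C)(C)O[Si](CC)(CC)CC | intermediate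
17 | tributyltin enolate from 5 | C=C[C@@]1(C)CC(O[Sn](CCCC)(CCCC)CCCC)=CC[C@@H]1C(=C)C | intermediate
18 | (2S,4R,5R)-2-alkenyl-4-isopropenyl-5-methyl-5-vinylcyclohexanone (full C20 skeleton) | C=C[C@@]1(C)CC(=O)[C@H](/C(C)=C/[C@@H]2OC(C)(C)O[C@@H]2C(C)(C)O[Si](CC)(CC)CC)C[C@@H]1C(=C)C | intermediate
19 | cyclohexanol from 18 (carbinol epimers) | C=C[C@@]1(C)CC(O)[C@H](/C(C)=C/[C@@H]2OC(C)(C)O[C@@H]2C(C)(C)O[Si](CC)(CC)CC)C[C@@H]1C(=C)C | intermediate
20 | O-phenyl thionocarbonate of 19 | C=C[C@@]1(C)CC(OC(=S)Oc2ccccc2)[C@H](/C(C)=C/[C@@H]2OC(C)(C)O[C@@H]2C(C)(C)O[Si](CC)(CC)CC)C[C@@H]1C(=C)C | intermediate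
21 | deoxygenated protected lobane | C=C[C@@]1(C)CC[C@H](/C(C)=C/[C@@H]2OC(C)(C)O[C@@H]2C(C)(C)O[Si](CC)(CC)CC)C[C@@H]1C(=C)C | intermediate
22 | lobane triol | C=C[C@@]1(C)CC[C@H](/C(C)=C/[C@H](O)[C@H](O)C(C)(C)O)C[C@@H]1C(=C)C | intermediate
23 | CNP0119763.1, the 3,4-diacetate | C=C[C@@]1(C)CC[C@H](/C(C)=C/[C@H](OC(C)=O)[C@H](OC(C)=O)C(C)(C)O)C[C@@H]1C(=C)C | target

**Step count**
Total: 16 steps. Longest linear sequence: 14 steps (steps 3–10, then 11–16, from lactone 6).

**Steps most likely to fail**

Step 11 (fragment union). Transmetalation and reductive elimination at a secondary enolate carbon with a 1-methylalkenyl partner may be slow. Proton exchange between product and tin enolate may erode the enolate regiochemistry. The extended enolate of 18 may expel the allylic dioxolane oxygen by 1,6-elimination during epimerisation. The fallback reverses the polarity of the ring partner; it sets out from enol acetate 5 and iodide 16 and returns at ketone 18. Tsuji dehydrogenation of the tin enolate of 5 (Bu3SnOMe, Pd(OAc)2, allyl methyl carbonate, MeCN, reflux) should give (4R,5R)-4-isopropenyl-5-methyl-5-vinylcyclohex-2-en-1-one F1, the other α side being blocked by the quaternary carbon. Iodination (I2, pyridine, CH2Cl2) should give 2-iodo-4-isopropenyl-5-methyl-5-vinylcyclohex-2-en-1-one F2. Iodide 16 is converted by t-BuLi (Et2O, −78 °C) and ZnCl2 into the (E)-alkenylzinc chloride F3. Negishi coupling of F2 with F3 (Pd(PPh3)4, THF, rt) should give the cross-conjugated 2-alkenylcyclohex-2-enone F4. Conjugate reduction with [(Ph3P)CuH]6 in wet benzene and protonation to the equatorial epimer then gives 18.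

Step 2 (key fragmentation). The tertiary cation may undergo a hydride shift into the ring followed by migration of vinyl or methyl from the neighbouring quaternary carbon. It may lose the ring proton instead of a methyl proton, giving an isopropylidene group and erasing the stereocentre. The Lewis acid may also acetylate the product alkenes. The fallback separates ring opening from alkene formation; it sets out from ketone 4 and returns at enol acetate 5. Iodotrimethylsilane (TMSCl, NaI, MeCN, 0 °C) should open the same C1–C6 bond to (4S,5R)-4-(2-iodopropan-2-yl)-5-methyl-5-vinyl-1-(trimethylsilyloxy)cyclohex-1-ene F5. Dehydroiodination with DBU (PhMe, 50 °C) should give the isopropenyl silyl enol ether F6. MeLi (THF, 0 °C) releases the regiodefined lithium enolate F7, and acetic anhydride O-acetylates it to 5.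

Step 14 (radical deoxygenation). The ring radical is homoallylic to the side-chain alkene and may undergo a 1,2-alkenyl shift through a cyclopropylcarbinyl radical, or add across the ring to the isopropenyl group, before hydrogen transfer. The fallback is a polar reduction that skips steps 12–14; it sets out from ketone 18 and returns at 21. Condensation with TsNHNH2 (EtOH, rt) should give the tosylhydrazone F8. Reduction with catecholborane (CHCl3, 0 °C) followed by NaOAc·3H2O at reflux converts the C=N carbon into CH2 with loss of nitrogen and sulfinate, and the α-stereocentre is kept.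

**Further compounds**
F1 | step 11 | (4R,5R)-4-isopropenyl-5-methyl-5-vinylcyclohex-2-en-1-one | C=C[C@@]1(C)CC(=O)C=C[C@@H]1C(=C)C
F2 | step 11 | 2-iodo-4-isopropenyl-5-methyl-5-vinylcyclohex-2-en-1-one | C=C[C@@]1(C)CC(=O)C(I)=C[C@@H]1C(=C)C
F3 | step 11 | (E)-alkenylzinc chloride from 16 | Cl[Zn]/C(C)=C/[C@@H]1OC(C)(C)O[C@@H]1C(C)(C)O[Si](CC)(CC)CC
F4 | step 11 | cross-conjugated 2-alkenylcyclohex-2-enone | C=C[C@@]1(C)CC(=O)C(/C(C)=C/[C@@H]2OC(C)(C)O[C@@H]2C(C)(C)O[Si](CC)(CC)CC)=C[C@@H]1C(=C)C
F5 | step 2 | (4S,5R)-4-(2-iodopropan-2-yl)-5-methyl-5-vinyl-1-(trimethylsilyloxy)cyclohex-1-ene | C=C[C@@]1(C)CC(O[Si](C)(C)C)=CC[C@@H]1C(C)(C)I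
F6 | step 2 | (4R,5R)-4-isopropenyl-5-methyl-5-vinyl-1-(trimethylsilyloxy)cyclohex-1-ene | C=C[C@@]1(C)CC(O[Si](C)(C)C)=CC[C@@H]1C(=C)C
F7 | step 2 | lithium enolate corresponding to 5 | C=C[C@@]1(C)CC(O[Li])=CC[C@@H]1C(=C)C
F8 | step 14 | tosylhydrazone of 18 | C=C[C@@]1(C)CC(=NNS(=O)(=O)c3ccc(C)cc3)[C@H](/C(C)=C/[C@@H]2OC(C)(C)O[C@@H]2C(C)(C)O[Si](CC)(CC)CC)C[C@@H]1C(=C)C
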